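All runs are calculated from invented constants, noise included.

Z stood at 61.0 % in the eta run, with the same 0.70 equiv of G as the flask asked about here but half its concentration of X. The question is whether that plateau carries over.

| flask | X | G | remark | time |
|---|---|---|---|---|
| gamma | 0.80 M | 0.35 equiv | run made earlier |  |
| epsilon | 0.80 M | 1.4 equiv | run made earlier |  |
| eta | 0.40 M | 0.70 equiv | run made earlier |  |
| flask | 0.80 M | 0.700 equiv |  | 1.0 h |

| run | time / min | Z / % | X / % |
|---|---|---|---|
| gamma | 10.0 | 34.3 | 69.8 |
| gamma | 25.0 | 33.3 | 66.1 |
| gamma | 50.0 | 34.2 | 66.7 |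
| gamma | 80.0 | 33.1 | 66.1 |
| epsilon | 6.00 | 79.0 | 18.6 |
| epsilon | 12.0 | 87.7 | 12.9 |
| epsilon | 30.0 | 88.0 | 11.6 |
| epsilon | 80.0 | 91.1 | 10.9 |
| eta | 6.00 | 39.9 | 61.0 |
| eta | 12.0 | 50.8 | 48.0 |
| eta | 30.0 | 60.7 | 40.9 |
| eta | 80.0 | 61.0 | 37.4 |

(each reading ± 1 percentage point)

- at 1.0 h, what has stopped the reaction, if anything has (forward and back rates have come level / all of X has reacted / G has run out first / it is still moving)
- Z at 1.0 h, in percent of the X charged

- the reaction counts as stopped when no species that holds the X changes by six tenths of a point or more over the second half of the time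

*Did G run out in eta?* No. Gamma stops near 33.1 % Z on 0.35 equiv of G, so X and G go one for one. That leaves eta at 80.0 min with 0.0900 equiv of G beside 37.4 % X. Both are present, so I read a balance.

*A balance of what?* Take z, x and g as Z, X and remaining G, per X charged. If X + G ⇌ Z were the whole reaction, z/(x·g·c), with c the X charged, would hold still. It gives 45.3 M⁻¹ in eta and 21.4 M⁻¹ in epsilon. With an unseen co-product formed one for one with Z, z·z/(x·g) gives 11.1 and 15.6.

*Those differ too.* Yes, but by a smaller factor than the first pair, and the small g and x carry the 1 percentage point scatter. My reading is their geometric mean, K = 13.1, the level ratio (equilibrium constant): z·z/(x·g) where forward and back rates are equal. At any moment, the quotient over K is back rate over forward rate.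

*And at 0.80 M?* K has no unit, so concentration does not enter. The balance gives z = 62.2 %. Eta was still moving at 30.0 min: its X reads 40.9 % there and 37.4 % at 80.0 min. Gamma, at the flask's 0.80 M of X, reads X 66.1 % at 25.0 min and 66.1 % at 80.0 min, so I expect the flask to have reached its level by 1.0 h.

The forecast says the same: forward and back rates have come level, with Z at 62 %, range 60 % to 64 %, on the ground that “K is dimensionless, so concentration does not shift the position.”

The flask gives 62.1 % Z at 1.0 h: forward and back rates have come level. Over the second half of the time, nothing moved by more than 0.052 points.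

    X + G ⇌ Z + D (K = 13.0, k = 0.00800 M⁻¹ s⁻¹)

At 0.100 h the flask held 52.2 % Z, 47.8 % X and 25.4 % of its G. The quotient was 3.20, so against the read K the back rate was already a quarter of the forward rate.

For a neighbour flask with 1.20 equiv of G, the read K gives z = 84.6 %. The computed flask has 84.5 % Z at 1.00 h.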